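**Earlier runs.** The grey run, with 1.5 equiv of free base, holds 1% electrophile at 5.00 min. The teal run, with 1.3 equiv, holds 3%. Both were charged with 1.8 equiv of solid nucleophile.

| setting | grey | teal | maple | elm |
|---|---|---|---|---|
| electrophile | 47 mM | 47 mM | 47 mM | 47 mM |
| free base | 1.5 equiv | 1.3 equiv | 1.20 equiv | 1.60 equiv |
| solid nucleophile | 1.8 equiv | 1.8 equiv | 1.80 equiv | 1.80 equiv |
| remark | run made earlier | run made earlier |  |  |
| time |  |  | 5.0 min | 5.0 min |

| run | time / min | electrophile / % | target / % |
|---|---|---|---|
| grey | 0.417 | 83 | 15 |
| grey | 0.833 | 66 | 34 |
| grey | 1.33 | 47 | 53 |
| grey | 2.50 | 10 | 88 |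
| grey | 5.00 | 1 | 93 |
| teal | 1.00 | 59 | 39 |
| teal | 2.00 | 14 | 80 |
| teal | 3.00 | 6 | 90 |
| teal | 4.00 | 2 | 97 |
| teal | 5.00 | 3 | 90 |

(scatter of a reading: 2 percentage points)

- solid, in amounts per volume of the solution: solid nucleophile
- on the list of suspects stand: acid set free + target -> side product; electrophile + nucleophile -> acid set free + target; solid nucleophile <-> nucleophile; nucleophile + acid set free <-> protonated nucleophile; 2 nucleophile -> self-condensation product; acid set free + free base <-> salt of the base
- at the start none of the solid nucleophile is in solution

* part of the electrophile that has reacted at the end, maple
* part of the electrophile that has reacted at the end, elm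
* what raising the equivalents of free base from its lowest to its highest value here does to the part of the electrophile that has reacted (changes below 5 percentage points count as none) (it rises / no change / it falls)

**Two ways.** The first way counts nucleophile. Each electrophile that reacts takes one nucleophile and sets one acid free. If that acid then takes a second nucleophile, as protonated nucleophile, the charge covers 90.0% of the electrophile. The second way reads the flask: the teal run has 97.0% reacted and the grey run 99.0%. They part by 7 percentage points at least, more than the scatter of 2 points, so the count cheats: some acid goes elsewhere.

**Base demand.** The gap has a size. The base demand is twice the electrophile charged minus the solid nucleophile charged: the acid that must leave other than onto nucleophile, chiefly to the free base, for the electrophile to finish. Here it is 9.40 mM, the same for maple and elm. That is 16.7% of maple's free base, less than its charge. So this reckoning places both flasks near the earlier runs, between 97.0% and 99.0%, with no change between them.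

**Forecast and result.** The forecast gives 97% for maple, 99% for elm and no change, holding that “The base only needs to capture the one equivalent of acid released.”, and the demand here is less than that one equivalent. The flasks give 98.0% and 98.5%, a change of 0.55 points: no change.

    acid set free + target → side product (k = 0.626 L mol⁻¹ s⁻¹)
    electrophile + nucleophile → acid set free + target (k = 10.9 L mol⁻¹ s⁻¹)
    solid nucleophile ⇌ nucleophile, rate k3*(cs3 - [nucleophile]) while solid is left; crystals form when [nucleophile] > cs3 (solubility = 18.0 mM, k = 0.0376 s⁻¹)
    nucleophile + acid set free ⇌ protonated nucleophile, settled at all times (K = 1.12 × 10⁵ L mol⁻¹)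
    2 nucleophile → self-condensation product (k = 1.06 L mol⁻¹ s⁻¹)
    acid set free + free base ⇌ salt of the base (K = 623 L mol⁻¹, k = 3.11 L mol⁻¹ s⁻¹)

**The neighbour.** In maple at 5.00 min, [salt of the base] plus side product comes to 9.24 mM against the demand of 9.40 mM. A neighbour of elm charged with 1.10 equiv of solid nucleophile has a demand of 42.3 mM. Its [salt of the base] plus side product reaches 20.2 mM at 5.00 min, less than that. It reacts 76.8% of its electrophile, above its count of 55.0%. In that neighbour at the end, 0.39% of the solid nucleophile charge stands as solid or dissolved, 15.2 mM is held as protonated nucleophile, and 77% of the free base is still there.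

The readings were generated by integration for an exercise, and the scatter is random.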